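## Retrosynthetic overview

1. The labile C3–H stereocentre is set second to last. The (3S)-ketone comes from enantioselective protonation of the C3=C4 enol silane of the isoflavanone, and only a buffered desilylation follows.
2. Ring C of that enol silane (a 4-siloxy-2H-chromene) is cut at C2–C3 and at C4–C4a. This gives a ring A aryloxymethyl pivalate (O1, C2) and a ring B siloxy alkyne (C3, C4), joined in one silylium-catalysed cationic [4+2] annulation.
3. Enabling feature: the aryl ether unit O1–C8a=C4a of ring A, with C4a para to the C7 oxygen, turns ArO–CH2+ into a cationic 2-oxadiene C2=O1+–C8a=C4a. The C3–C4(=O) unit has the oxidation level of an ynol, and a silyl group on C4a ends the cascade as a traceless leaving group.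
4. Ring A partner: symmetric 4,6-dibromoresorcinol, retro-Brook shift (frees O1 alone, puts Si on C4a), Stille prenylation at C6. Ring B partner: 4-bromo-2,5-dimethoxybenzaldehyde, Baeyer–Villiger oxidation, Sonogashira coupling, acetylide oxidation.
5. Ring order: rings A and B are bought as arenes, and ring C is the only ring formed (key step).

Key step: step 8

Assumption: chromanone numbering is used (O1, C2, C3, C4, C4a, C5–C8, C8a; ring B primed), and the single stereocentre of the given SMILES reads as 3S.

## Route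

Step 1
Reactants: 1 4,6-dibromoresorcinol
Product: 2 4,6-dibromo-1,3-bis(tert-butyldimethylsilyloxy)benzene
Conditions: TBSCl (2.4 equiv), imidazole, DMF, rt
Reagents that add atoms: tert-butyldimethylsilyl chloride, CC(C)(C)[Si](C)(C)Cl
Why: Imidazole-promoted silylation of phenols, which keeps the mirror symmetry of 1 so that the two Br/OSi pairs stay equivalent for step 2.

Step 2
Reactants: 2 4,6-dibromo-1,3-bis(tert-butyldimethylsilyloxy)benzene; 3 iodomethyl pivalate
Product: 6 [4-bromo-2-(tert-butyldimethylsilyl)-5-(tert-butyldimethylsilyloxy)phenoxy]methyl pivalate, via aryllithium 4 (not isolated), via lithium phenoxide 5 (not isolated)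
Conditions: n-BuLi (1.05 equiv), THF, −78 °C → rt; then 3, DMPU, 0 °C → rt
Reagents that add atoms: none
Why: Bromine–lithium exchange with one equivalent of n-BuLi gives 4, whose ortho silyl ether undergoes the retro-Brook (1,3 O-to-C) silyl shift on warming, freeing only the oxygen that becomes O1 and placing silicon on the carbon that becomes C4a, and Williamson-type alkylation of 5 by the very reactive α-acyloxy iodide 3 should follow because the hindered pivaloyl carbonyl resists acyl transfer.

Step 3
Reactants: 6 [4-bromo-2-(tert-butyldimethylsilyl)-5-(tert-butyldimethylsilyloxy)phenoxy]methyl pivalate; 7 tributyl(3-methylbut-2-enyl)stannane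
Product: 8 [2-(tert-butyldimethylsilyl)-5-(tert-butyldimethylsilyloxy)-4-(3-methylbut-2-enyl)phenoxy]methyl pivalate
Conditions: Pd(PPh3)4 (5 mol %), toluene, 110 °C
Reagents that add atoms: none
Why: Migita–Kosugi–Stille allylation of an aryl bromide under neutral conditions that the acetal ester, the aryl silane and the silyl ether tolerate, with reductive elimination at the less substituted allyl terminus expected to give the linear prenyl arene.

Step 4
Reactants: 9 4-bromo-2,5-dimethoxybenzaldehyde
Product: 11 4-bromo-2,5-dimethoxyphenol, via aryl formate 10 (not isolated)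
Conditions: mCPBA, CH2Cl2, rt; aq. NaHCO3 wash; then K2CO3 (cat.), MeOH, rt
Reagents that add atoms: 3-chloroperbenzoic acid, OOC(=O)c1cccc(Cl)c1
Why: Baeyer–Villiger oxidation of an electron-rich benzaldehyde (aryl migration favoured by the ortho methoxy group) followed by methanolysis of the formate, a Dakin-type exchange of CHO for OH.

Step 5
Reactants: 11 4-bromo-2,5-dimethoxyphenol
Product: 12 (4-bromo-2,5-dimethoxyphenoxy)triisopropylsilane
Conditions: TIPSCl, imidazole, DMF, rt
Reagents that add atoms: triisopropylsilyl chloride, CC(C)[Si](Cl)(C(C)C)C(C)C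
Why: Standard phenol silylation, with the bulky triisopropylsilyl group chosen so that the aryl silyl ether survives the organolithium and peroxide reagents of step 7.

Step 6
Reactants: 12 (4-bromo-2,5-dimethoxyphenoxy)triisopropylsilane; 13 ethynyltrimethylsilane
Product: 14 {[2,5-dimethoxy-4-(triisopropylsilyloxy)phenyl]ethynyl}trimethylsilane
Conditions: PdCl2(PPh3)2 (3 mol %), CuI (5 mol %), Et3N, 80 °C
Reagents that add atoms: none
Why: Sonogashira coupling of an aryl bromide with a silyl-capped acetylene, which brings in the two carbons that become C3 and C4.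

Step 7
Reactants: 14 {[2,5-dimethoxy-4-(triisopropylsilyloxy)phenyl]ethynyl}trimethylsilane
Product: 17 {[2,5-dimethoxy-4-(triisopropylsilyloxy)phenyl]ethynyloxy}triisopropylsilane, via lithium acetylide 15 (not isolated), via lithium ynolate 16 (not isolated)
Conditions: MeLi·LiBr, THF, −78 → 0 °C; LiOOt-Bu (from t-BuOOH and LiN(SiMe3)2), −78 → 0 °C; TIPSOTf, −78 → 0 °C
Reagents that add atoms: tert-butyl hydroperoxide, CC(C)(C)OO; triisopropylsilyl triflate, CC(C)[Si](C(C)C)(C(C)C)OS(=O)(=O)C(F)(F)F
Why: Desilylative lithiation of the alkynylsilane gives 15, oxygen transfer from lithium tert-butyl peroxide gives ynolate 16, and the hard, bulky silyl triflate traps it on oxygen, which is the established sequence for making siloxy alkynes from acetylides.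

Step 8
Reactants: 8 [2-(tert-butyldimethylsilyl)-5-(tert-butyldimethylsilyloxy)-4-(3-methylbut-2-enyl)phenoxy]methyl pivalate; 17 {[2,5-dimethoxy-4-(triisopropylsilyloxy)phenyl]ethynyloxy}triisopropylsilane
Product: 20 7-(tert-butyldimethylsilyloxy)-3-[2,5-dimethoxy-4-(triisopropylsilyloxy)phenyl]-6-(3-methylbut-2-enyl)-4-(triisopropylsilyloxy)-2H-chromene, via aryloxycarbenium ion 18 (not isolated), via silyl ketenium ion 19 (not isolated)
Conditions: Me3SiNTf2 (10 mol %), 2,6-di-tert-butyl-4-methylpyridine (15 mol %), 4 Å molecular sieves, CH2Cl2, −78 → −20 °C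
Reagents that add atoms: none
Why: Proposed new method: the silyl triflimide silylates the pivalate carbonyl of 8 and releases 18, a cationic 2-oxadiene (C2=O1+–C8a=C4a), whose CH2 carbon is attacked by the oxygen-polarised β-carbon of 17 (C2–C3 bond) to give ketenium ion 19, whose sp carbon C4 is then attacked by C4a of ring A (C4–C4a bond) while the C4a silyl group leaves as the chain-carrying silylium ion, so that no proton is released. The closest known reaction types are the oxa-Povarov reaction (aryl oxocarbenium ions plus alkenes give chromans), the cationic polar cycloaddition of aryl thionium ions with alkynes, the addition of siloxy alkynes to oxocarbenium ions and the acid-induced closure of siloxy-alkyne-derived ketenium ions onto arenes to give tetralone enol silanes, whereas their union with a formaldehyde-level aryloxycarbenium ion and an ipso-silyl terminator is new. Ring C closes as a stepwise formal [4+2] annulation, the second bond by a 6-exo-dig attack counted on the C=O+ bond of the ketenium ion (6-endo-dig counted on the former alkyne), with the in-plane approach that the O1–C2 tether allows. No stereocentre is formed: C3 emerges sp2 in a tetrasubstituted enol silane, which holds C4 at the ketone oxidation level and keeps the labile C3–H centre unformed until step 9. The step needs closure at C4a and not at C8 (secured by the ipso-directing β-silicon effect at C4a, the para C7 oxygen and the bulk of the C7 silyl ether next to C8), reaction of the cation with the ynol ether and not with the prenyl alkene or an arene (secured by the much higher π-nucleophilicity of the ynol ether and by the buffered, proton-free medium), and carbon rather than O1 attack on the ketenium ion (the aryl ether oxygen is a poor donor and the oxetenium ring is strained).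

Step 9
Reactants: 20 7-(tert-butyldimethylsilyloxy)-3-[2,5-dimethoxy-4-(triisopropylsilyloxy)phenyl]-6-(3-methylbut-2-enyl)-4-(triisopropylsilyloxy)-2H-chromene
Product: 21 (3S)-7-(tert-butyldimethylsilyloxy)-3-[2,5-dimethoxy-4-(triisopropylsilyloxy)phenyl]-6-(3-methylbut-2-enyl)chroman-4-one
Conditions: BINOL-derived N-triflyl thiophosphoramide bearing 3,3'-bis(2,4,6-triisopropylphenyl) groups (5 mol %), MeOH (1.5 equiv), toluene, −40 °C → rt
Reagents that add atoms: none
Why: Catalytic enantioselective protonation of the silyl enol ether of an α-aryl cyclic ketone by a strong chiral Brønsted acid, in which C3 is set by face-selective proton transfer inside the chiral ion pair, methanol removes the silyl group and regenerates the acid, the enol silane is far more basic than the prenyl alkene, and the catalyst antipode that delivers 3S is fixed in a trial run.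

Step 10
Reactants: 21 (3S)-7-(tert-butyldimethylsilyloxy)-3-[2,5-dimethoxy-4-(triisopropylsilyloxy)phenyl]-6-(3-methylbut-2-enyl)chroman-4-one
Product: 22 (3S)-7-hydroxy-3-(4-hydroxy-2,5-dimethoxyphenyl)-6-(3-methylbut-2-enyl)chroman-4-one
Conditions: HF·pyridine, extra pyridine, THF, 0 °C → rt
Reagents that add atoms: none
Why: Fluoride cleavage of the two aryl silyl ethers in a weakly acidic buffered medium, in which the α-aryl ketone should not enolise (C3 is kept) and the prenyl/phenol pair should not cyclise.

## Compound list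

1 | 4,6-dibromoresorcinol | Oc1cc(O)c(Br)cc1Br | starting material
2 | 4,6-dibromo-1,3-bis(tert-butyldimethylsilyloxy)benzene | CC(C)(C)[Si](C)(C)Oc1cc(O[Si](C)(C)C(C)(C)C)c(Br)cc1Br | intermediate
3 | iodomethyl pivalate | CC(C)(C)C(=O)OCI | starting material
4 | 5-bromo-2,4-bis(tert-butyldimethylsilyloxy)phenyllithium | [Li]c1cc(Br)c(O[Si](C)(C)C(C)(C)C)cc1O[Si](C)(C)C(C)(C)C | intermediate
5 | lithium 4-bromo-2-(tert-butyldimethylsilyl)-5-(tert-butyldimethylsilyloxy)phenoxide | [Li+].[O-]c1cc(O[Si](C)(C)C(C)(C)C)c(Br)cc1[Si](C)(C)C(C)(C)C | intermediate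
6 | [4-bromo-2-(tert-butyldimethylsilyl)-5-(tert-butyldimethylsilyloxy)phenoxy]methyl pivalate | CC(C)(C)C(=O)OCOc1cc(O[Si](C)(C)C(C)(C)C)c(Br)cc1[Si](C)(C)C(C)(C)C | intermediate
7 | tributyl(3-methylbut-2-enyl)stannane | CCCC[Sn](CCCC)(CCCC)CC=C(C)C | starting material
8 | [2-(tert-butyldimethylsilyl)-5-(tert-butyldimethylsilyloxy)-4-(3-methylbut-2-enyl)phenoxy]methyl pivalate | CC(C)(C)C(=O)OCOc1cc(O[Si](C)(C)C(C)(C)C)c(CC=C(C)C)cc1[Si](C)(C)C(C)(C)C | intermediate
9 | 4-bromo-2,5-dimethoxybenzaldehyde | COc1cc(C=O)c(OC)cc1Br | starting material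
10 | 4-bromo-2,5-dimethoxyphenyl formate | COc1cc(OC=O)c(OC)cc1Br | intermediate
11 | 4-bromo-2,5-dimethoxyphenol | COc1cc(O)c(OC)cc1Br | intermediate
12 | (4-bromo-2,5-dimethoxyphenoxy)triisopropylsilane | COc1cc(O[Si](C(C)C)(C(C)C)C(C)C)c(OC)cc1Br | intermediate
13 | ethynyltrimethylsilane | C#C[Si](C)(C)C | starting material
14 | {[2,5-dimethoxy-4-(triisopropylsilyloxy)phenyl]ethynyl}trimethylsilane | COc1cc(O[Si](C(C)C)(C(C)C)C(C)C)c(OC)cc1C#C[Si](C)(C)C | intermediate
15 | lithium [2,5-dimethoxy-4-(triisopropylsilyloxy)phenyl]acetylide | [Li]C#Cc1cc(OC)c(O[Si](C(C)C)(C(C)C)C(C)C)cc1OC | intermediate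
16 | lithium [2,5-dimethoxy-4-(triisopropylsilyloxy)phenyl]ethynolate | [Li+].[O-]C#Cc1cc(OC)c(O[Si](C(C)C)(C(C)C)C(C)C)cc1OC | intermediate
17 | {[2,5-dimethoxy-4-(triisopropylsilyloxy)phenyl]ethynyloxy}triisopropylsilane | CC(C)[Si](C(C)C)(C(C)C)OC#Cc1cc(OC)c(O[Si](C(C)C)(C(C)C)C(C)C)cc1OC | intermediate
18 | aryloxycarbenium (methylene aryloxonium) triflimide derived from 8 | C=[O+]c1cc(O[Si](C)(C)C(C)(C)C)c(CC=C(C)C)cc1[Si](C)(C)C(C)(C)C.FC(F)(F)S(=O)(=O)[N-]S(=O)(=O)C(F)(F)F | intermediate
19 | O-triisopropylsilyl ketenium triflimide carrying the aryloxymethyl group and ring B on C3 | CC(C)[Si](C(C)C)(C(C)C)[O+]=C=C(COc1cc(O[Si](C)(C)C(C)(C)C)c(CC=C(C)C)cc1[Si](C)(C)C(C)(C)C)c1cc(OC)c(O[Si](C(C)C)(C(C)C)C(C)C)cc1OC.FC(F)(F)S(=O)(=O)[N-]S(=O)(=O)C(F)(F)F | intermediate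
20 | 7-(tert-butyldimethylsilyloxy)-3-[2,5-dimethoxy-4-(triisopropylsilyloxy)phenyl]-6-(3-methylbut-2-enyl)-4-(triisopropylsilyloxy)-2H-chromene | COc1cc(C2=C(O[Si](C(C)C)(C(C)C)C(C)C)c3cc(CC=C(C)C)c(O[Si](C)(C)C(C)(C)C)cc3OC2)c(OC)cc1O[Si](C(C)C)(C(C)C)C(C)C | intermediate
21 | (3S)-7-(tert-butyldimethylsilyloxy)-3-[2,5-dimethoxy-4-(triisopropylsilyloxy)phenyl]-6-(3-methylbut-2-enyl)chroman-4-one | COc1cc([C@H]2COc3cc(O[Si](C)(C)C(C)(C)C)c(CC=C(C)C)cc3C2=O)c(OC)cc1O[Si](C(C)C)(C(C)C)C(C)C | intermediate
22 | (3S)-7-hydroxy-3-(4-hydroxy-2,5-dimethoxyphenyl)-6-(3-methylbut-2-enyl)chroman-4-one | COc1cc([C@H]2COc3cc(O)c(CC=C(C)C)cc3C2=O)c(OC)cc1O | target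

## Step count and risks

Total steps: 10. Longest linear sequence: 7 (steps 4, 5, 6, 7, 8, 9, 10).

**Step 8.**
- What may go wrong:
  - Ionisation of the acetal ester may be too slow at low temperature.
  - The ketenium ion may be captured by O1 (oxetenium formation and ring opening), or reversibly by the 2'-methoxy oxygen.
  - The ynol ether may oligomerise.
- Fallback: the two bonds are made one after the other by known reactions. It sets out from 17 and 8 and comes back to the route at 20.
  - Hydration and hydrolysis of 17 in one flask (aq. CF3CO2H, THF) gives 2-[2,5-dimethoxy-4-(triisopropylsilyloxy)phenyl]acetic acid F1.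
  - LiN(SiMe3)2 (2.2 equiv) and Me3SiCl convert it into the bis(trimethylsilyl) ketene acetal F2.
  - Mukaiyama-type alkylation of F2 with 8 (Me3SiOTf cat., CH2Cl2, −78 °C) and aqueous work-up gives the racemic 3-aryloxy-2-arylpropanoic acid F3.
  - 1-Chloro-N,N,2-trimethylpropenylamine gives, under neutral conditions, the acid chloride F4.
  - SnCl4 (CH2Cl2, −78 °C) closes ring C by intramolecular Friedel–Crafts ipso-acylation of the aryl silane to the racemic protected isoflavanone F5.
  - Soft enolisation (TIPSOTf, Et3N, CH2Cl2) returns 20.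

**Step 9.**
- What may go wrong:
  - Facial selectivity of the proton transfer may be poor.
  - Removal of the bulky triisopropylsilyl group may be sluggish, which would make protonation reversible.
- Fallback: the centre is set by reduction instead of protonation. It sets out from 20 and comes back at 21.
  - Hydrolysis of 20 (aq. HCl, THF) gives the racemic protected isoflavanone F6 (same structure as F5).
  - Noyori–Ikariya asymmetric transfer hydrogenation under dynamic kinetic resolution (RuCl(p-cymene)[(S,S)-TsDPEN], HCO2H/Et3N, EtOAc, rt), a reaction known for isoflavanones, should give the cis-(3S,4S)-isoflavan-4-ol F7. C3 epimerises in the amine medium while one enantiomer is reduced faster.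
  - Dess–Martin periodinane with NaHCO3 (CH2Cl2, 0 °C) removes the C4 centre and returns 21 with C3 untouched.

**Step 3.**
- What may go wrong:
  - Oxidative addition to the hindered, electron-rich bromide may be slow.
  - Allyl transposition may lead to the branched isomer.
  - The aryl silyl ether may be lost at high temperature.
- Fallback: the prenyl group is brought in before the acetal ester, which opens the way to room-temperature organozinc chemistry. It sets out from 2 and comes back at 8.
  - n-BuLi (THF, −78 °C → rt) followed by an NH4Cl quench gives 4-bromo-2-(tert-butyldimethylsilyl)-5-(tert-butyldimethylsilyloxy)phenol F8.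
  - Linear-selective Negishi coupling (Me2C=CHCH2ZnBr, 2.5 equiv, Pd(OAc)2, CPhos, THF, rt) gives 2-(tert-butyldimethylsilyl)-5-(tert-butyldimethylsilyloxy)-4-(3-methylbut-2-enyl)phenol F9.
  - NaH and 3 (THF/DMF, 0 °C) give 8.

## Further compounds

F1 | step 8 | 2-[2,5-dimethoxy-4-(triisopropylsilyloxy)phenyl]acetic acid | COc1cc(CC(=O)O)c(OC)cc1O[Si](C(C)C)(C(C)C)C(C)C
F2 | step 8 | bis(trimethylsilyl) ketene acetal of F1 | COc1cc(C=C(O[Si](C)(C)C)O[Si](C)(C)C)c(OC)cc1O[Si](C(C)C)(C(C)C)C(C)C
F3 | step 8 | racemic 3-[2-(tert-butyldimethylsilyl)-5-(tert-butyldimethylsilyloxy)-4-(3-methylbut-2-enyl)phenoxy]-2-[2,5-dimethoxy-4-(triisopropylsilyloxy)phenyl]propanoic acid | COc1cc(C(COc2cc(O[Si](C)(C)C(C)(C)C)c(CC=C(C)C)cc2[Si](C)(C)C(C)(C)C)C(=O)O)c(OC)cc1O[Si](C(C)C)(C(C)C)C(C)C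
F4 | step 8 | acid chloride of F3 (racemic) | COc1cc(C(COc2cc(O[Si](C)(C)C(C)(C)C)c(CC=C(C)C)cc2[Si](C)(C)C(C)(C)C)C(=O)Cl)c(OC)cc1O[Si](C(C)C)(C(C)C)C(C)C
F5 | step 8 | racemic 7-(tert-butyldimethylsilyloxy)-3-[2,5-dimethoxy-4-(triisopropylsilyloxy)phenyl]-6-(3-methylbut-2-enyl)chroman-4-one | COc1cc(C2COc3cc(O[Si](C)(C)C(C)(C)C)c(CC=C(C)C)cc3C2=O)c(OC)cc1O[Si](C(C)C)(C(C)C)C(C)C
F6 | step 9 | racemic 7-(tert-butyldimethylsilyloxy)-3-[2,5-dimethoxy-4-(triisopropylsilyloxy)phenyl]-6-(3-methylbut-2-enyl)chroman-4-one | COc1cc(C2COc3cc(O[Si](C)(C)C(C)(C)C)c(CC=C(C)C)cc3C2=O)c(OC)cc1O[Si](C(C)C)(C(C)C)C(C)C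
F7 | step 9 | (3S,4S)-7-(tert-butyldimethylsilyloxy)-3-[2,5-dimethoxy-4-(triisopropylsilyloxy)phenyl]-6-(3-methylbut-2-enyl)chroman-4-ol (cis) | COc1cc([C@H]2COc3cc(O[Si](C)(C)C(C)(C)C)c(CC=C(C)C)cc3[C@H]2O)c(OC)cc1O[Si](C(C)C)(C(C)C)C(C)C
F8 | step 3 | 4-bromo-2-(tert-butyldimethylsilyl)-5-(tert-butyldimethylsilyloxy)phenol | Oc1cc(O[Si](C)(C)C(C)(C)C)c(Br)cc1[Si](C)(C)C(C)(C)C
F9 | step 3 | 2-(tert-butyldimethylsilyl)-5-(tert-butyldimethylsilyloxy)-4-(3-methylbut-2-enyl)phenol | Oc1cc(O[Si](C)(C)C(C)(C)C)c(CC=C(C)C)cc1[Si](C)(C)C(C)(C)C
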